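**Retrosynthetic overview**

- The target is a 3,3''-biflavanone, (2S,3R,2''S,3''R): two 2,3-trans flavanones joined C3–C3''. The last step is hydrogenolysis of five benzyl ethers.
- Key disconnection, made twice in one operation: in each half the C4–C4a bond (closure of pyranone ring C) together with the O1–C8a bond, by annulation of a β-silyloxy Weinreb amide with 3,5-bis(benzyloxy)benzyne. This leads back to an acyclic succinic bis(Weinreb amide) that already carries all four stereocenters.
- Enabling feature: in each ring A the ether oxygen O1 (on C8a) and the acyl carbon C4 (on C4a) sit on adjacent ring carbons, and C4a is flanked by the C5 oxygen. This is the pattern left when an alkoxide adds to a 3-alkoxyaryne at the remote carbon and the ortho carbanion is acylated.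
- The acyclic precursor comes from a succinyl bis(thioimide) by two sequential auxiliary-controlled anti-aldol reactions (4-methoxybenzaldehyde, then 4-(benzyloxy)benzaldehyde) that form C2–C3 and C2''–C3''. Anti aldols map onto 2,3-trans rings because the carbinol C–O bonds are never broken.
- Ring order: rings B are bought, both rings A arrive complete with the aryne, and the two rings C are closed last and together. Auxiliaries, silyl groups and N-methoxy-N-methyl groups are shed on the way.

Key step: step 8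

Remark (assumption): the MgBr2·OEt2-catalysed anti-aldol of N-acylthiazolidinethiones is taken to follow its usual sense (α-centre as in the boron syn-aldol of the same auxiliary, carbinol centre anti), which makes the (R)-auxiliary the right one. If the sense were opposite, the (S)-auxiliary would be used and nothing else changes.

Step 1
Reactants: 1 3,5-bis(benzyloxy)phenol
Product: 2 3,5-bis(benzyloxy)phenyl N-isopropylcarbamate
Conditions: i-PrNCO, Et3N (cat.), CH2Cl2, rt
Reagents that add atoms: isopropyl isocyanate, CC(C)N=C=O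
Why: Base-catalysed addition of the phenol O–H to the isocyanate (carbamoylation) should install a carbamate that directs ortho-metalation and can later be cleaved under mild conditions.

Step 2
Reactants: 2 3,5-bis(benzyloxy)phenyl N-isopropylcarbamate
Product: 6 3,5-bis(benzyloxy)-2-(trimethylsilyl)phenyl N-isopropylcarbamate, via N-silyl carbamate 3 (not isolated), via aryllithium 4 (not isolated), via bis-silyl carbamate 5 (not isolated)
Conditions: TBSOTf, TMEDA, Et2O, 0 °C → rt; then n-BuLi, TMEDA, −78 °C; then TMSCl, −78 °C → rt; aq. NaHSO4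
Reagents that add atoms: chlorotrimethylsilane, C[Si](C)(C)Cl
Why: In-situ N-silylation masks the N–H, directed ortho-metalation should then occur at the carbon flanked by the carbamate and a benzyloxy group (two cooperating directing groups; the two such positions are equivalent), TMSCl silylates that carbon and the N-silyl group is lost on aqueous work-up.

Step 3
Reactants: 6 3,5-bis(benzyloxy)-2-(trimethylsilyl)phenyl N-isopropylcarbamate
Product: 8 3,5-bis(benzyloxy)-2-(trimethylsilyl)phenyl trifluoromethanesulfonate, via silylphenol 7 (not isolated)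
Conditions: DBU, Et2NH, MeCN, 40 °C; then PhNTf2, rt
Reagents that add atoms: N-phenylbis(trifluoromethanesulfonimide), O=S(=O)(N(c1ccccc1)S(=O)(=O)C(F)(F)F)C(F)(F)F
Why: DBU-induced E1cB cleavage of the N–H carbamate (the isocyanate is trapped by Et2NH) should free the phenoxide, which is triflated in the same pot; this is the standard one-pot entry to ortho-silylaryl triflates.

Step 4
Reactants: 9 (R)-4-benzyl-1,3-thiazolidine-2-thione (first of two equivalents); 10 succinyl chloride
Product: 11 1,4-bis[(4R)-4-benzyl-2-thioxo-1,3-thiazolidin-3-yl]butane-1,4-dione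
Conditions: 9 (2 equiv in all), Et3N, DMAP (cat.), CH2Cl2, 0 °C → rt
Reagents that add atoms: (R)-4-benzyl-1,3-thiazolidine-2-thione (second equivalent of 9), S=C1N[C@H](Cc2ccccc2)CS1
Why: Twofold N-acylation, in which each acid chloride group of 10 acylates one molecule of the thiazolidinethione, should give the symmetric bis(thioimide); no stereocenter is formed.

Step 5
Reactants: 11 1,4-bis[(4R)-4-benzyl-2-thioxo-1,3-thiazolidin-3-yl]butane-1,4-dione (in excess, recovered); 12 4-methoxybenzaldehyde
Product: 13 (2R)-1,4-bis[(4R)-4-benzyl-2-thioxo-1,3-thiazolidin-3-yl]-2-[(S)-(4-methoxyphenyl)(trimethylsilyloxy)methyl]butane-1,4-dione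
Conditions: MgBr2·OEt2 (cat.), Et3N, TMSCl, EtOAc, rt; non-aqueous work-up (Et3N-deactivated silica)
Reagents that add atoms: chlorotrimethylsilane, C[Si](C)(C)Cl
Why: Magnesium-halide-catalysed direct anti-aldol of an N-acylthiazolidinethione (Evans-type auxiliary aldol: soft enolisation to the Z-magnesium enolate, boat-type addition to the aromatic aldehyde, O-silylation for turnover), in which the benzyl group of the (R)-auxiliary shields one enolate face so that C2 should be set as R and the carbinol carbon as S (anti), while the excess of symmetric 11 and the slower reaction of the β-branched product should stop the reaction at the mono-adduct.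

Step 6
Reactants: 13 (2R)-1,4-bis[(4R)-4-benzyl-2-thioxo-1,3-thiazolidin-3-yl]-2-[(S)-(4-methoxyphenyl)(trimethylsilyloxy)methyl]butane-1,4-dione; 14 4-(benzyloxy)benzaldehyde
Product: 15 (2R,3R)-1,4-bis[(4R)-4-benzyl-2-thioxo-1,3-thiazolidin-3-yl]-2-[(S)-[4-(benzyloxy)phenyl](trimethylsilyloxy)methyl]-3-[(S)-(4-methoxyphenyl)(trimethylsilyloxy)methyl]butane-1,4-dione
Conditions: MgBr2·OEt2 (cat.), Et3N, TMSCl, EtOAc, rt
Reagents that add atoms: chlorotrimethylsilane, C[Si](C)(C)Cl
Why: The same auxiliary-controlled anti-aldol at the remaining methylene (the already substituted α-carbon is a hindered methine and should not enolise) is governed by the second (R)-auxiliary, so the new pair of centres should form with the same sense (R at the α-carbon, S at the carbinol carbon), which completes the C2-type array of four stereocenters.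

Step 7
Reactants: 15 (2R,3R)-1,4-bis[(4R)-4-benzyl-2-thioxo-1,3-thiazolidin-3-yl]-2-[(S)-[4-(benzyloxy)phenyl](trimethylsilyloxy)methyl]-3-[(S)-(4-methoxyphenyl)(trimethylsilyloxy)methyl]butane-1,4-dione
Product: 16 (2R,3R)-2-[(S)-[4-(benzyloxy)phenyl](trimethylsilyloxy)methyl]-N1,N4-dimethoxy-3-[(S)-(4-methoxyphenyl)(trimethylsilyloxy)methyl]-N1,N4-dimethylbutanediamide
Conditions: MeNHOMe (excess), DMAP (cat.), CH2Cl2, rt
Reagents that add atoms: N,O-dimethylhydroxylamine (two equivalents are incorporated), CNOC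
Why: N-Acylthiazolidinethiones are active amides that amines displace under neutral conditions (aminolysis to Weinreb amides, once at each acyl group), which should spare the silyl ethers and the α-stereocenters, release the auxiliary for recovery, and leave acyl groups that neither lactonise with the γ-oxygen nor enolise readily.

Step 8
Reactants: 16 (2R,3R)-2-[(S)-[4-(benzyloxy)phenyl](trimethylsilyloxy)methyl]-N1,N4-dimethoxy-3-[(S)-(4-methoxyphenyl)(trimethylsilyloxy)methyl]-N1,N4-dimethylbutanediamide; 8 3,5-bis(benzyloxy)-2-(trimethylsilyl)phenyl trifluoromethanesulfonate (first equivalent; two are incorporated, one per half)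
Product: 19 (2S,2'S,3R,3'R)-5,5',7,7'-tetrakis(benzyloxy)-2-[4-(benzyloxy)phenyl]-2'-(4-methoxyphenyl)-[3,3'-bichromane]-4,4'-dione, via aryne 17 (not isolated), via dialkoxide 18 (not isolated)
Conditions: 8 (3 equiv in all), KF, 18-crown-6, THF, 0 °C → rt; aq. NH4Cl
Reagents that add atoms: 3,5-bis(benzyloxy)-2-(trimethylsilyl)phenyl trifluoromethanesulfonate (second equivalent of 8), C[Si](C)(C)c1c(OCc2ccccc2)cc(OCc2ccccc2)cc1OS(=O)(=O)C(F)(F)F
Why: Proposed new method: fluoride cleaves the two O–SiMe3 bonds of 16 and, in the same flask, converts two molecules of 8 into two molecules of aryne 17; each alkoxide of 18 adds to the aryne carbon remote from the neighbouring benzyloxy group (the future C8a), and the ortho carbanion so formed at the future C4a attacks the Weinreb carbonyl of its own half to give a tetrahedral adduct that collapses to the ketone, so that O1–C8a is made first and ring C is then closed by C4–C4a bond formation, once in each half. The closest known reaction types are the annulation of salicylate esters with arynes to xanthones (aryloxide addition followed by acyl capture of the aryl anion), the O–H insertion of aliphatic alcohols into arynes, and the Parham-type cyclisation of ortho-metalated aryl ethers onto Weinreb amides that gives chroman-4-ones; new here is an aliphatic β-alkoxide as the nucleophile, used twice in one operation. Each pyranone ring closes by a 6-exo-trig acyl substitution, the seven-membered closure onto the γ-amide being slower. No stereocenter is created: C2 and C2'' keep their configuration because only O–Si is exchanged for O–aryl (retention), and C3 and C3'' stay untouched provided the ketones remain masked as tetrahedral adducts until the mildly acidic quench, so the anti relationships from steps 5 and 6 become the two 2,3-trans rings. The step needs regioselective attack on the aryne (secured by the inductive and distortion effect of the 3-benzyloxy group, which thereby ends up at C5), acylation and not protonation of the aryl anion (secured by the aprotic medium and the absence of any free O–H, the silyl ethers serving as latent alkoxides), and capture of each alkoxide by an aryne before retro-aldol or lactonisation (secured by the amide level of both acyl groups and by the excess of 8 and fluoride, which keeps aryne at hand as each alkoxide is unveiled).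

Step 9
Reactants: 19 (2S,2'S,3R,3'R)-5,5',7,7'-tetrakis(benzyloxy)-2-[4-(benzyloxy)phenyl]-2'-(4-methoxyphenyl)-[3,3'-bichromane]-4,4'-dione
Product: 20 (2S,2'S,3R,3'R)-5,5',7,7'-tetrahydroxy-2-(4-hydroxyphenyl)-2'-(4-methoxyphenyl)-[3,3'-bichromane]-4,4'-dione (CNP0196568.1)
Conditions: H2 (1 atm), 10% Pd/C, EtOAc/MeOH, rt
Reagents that add atoms: none
Why: Hydrogenolysis of the five benzyl ethers over Pd/C under neutral conditions should leave the aryl methyl ether, the ketones and the four stereocenters untouched.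

**Compound list**

1 | 3,5-bis(benzyloxy)phenol | Oc1cc(OCc2ccccc2)cc(OCc2ccccc2)c1 | starting material
2 | 3,5-bis(benzyloxy)phenyl N-isopropylcarbamate | CC(C)NC(=O)Oc1cc(OCc2ccccc2)cc(OCc2ccccc2)c1 | intermediate
3 | 3,5-bis(benzyloxy)phenyl N-(tert-butyldimethylsilyl)-N-isopropylcarbamate (not isolated) | CC(C)N(C(=O)Oc1cc(OCc2ccccc2)cc(OCc2ccccc2)c1)[Si](C)(C)C(C)(C)C | intermediate
4 | {2,4-bis(benzyloxy)-6-[N-(tert-butyldimethylsilyl)-N-isopropylcarbamoyloxy]phenyl}lithium (not isolated) | CC(C)N(C(=O)Oc1cc(OCc2ccccc2)cc(OCc2ccccc2)c1[Li])[Si](C)(C)C(C)(C)C | intermediate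
5 | 3,5-bis(benzyloxy)-2-(trimethylsilyl)phenyl N-(tert-butyldimethylsilyl)-N-isopropylcarbamate (not isolated) | CC(C)N(C(=O)Oc1cc(OCc2ccccc2)cc(OCc2ccccc2)c1[Si](C)(C)C)[Si](C)(C)C(C)(C)C | intermediate
6 | 3,5-bis(benzyloxy)-2-(trimethylsilyl)phenyl N-isopropylcarbamate | CC(C)NC(=O)Oc1cc(OCc2ccccc2)cc(OCc2ccccc2)c1[Si](C)(C)C | intermediate
7 | 3,5-bis(benzyloxy)-2-(trimethylsilyl)phenol (present as its DBU salt, not isolated) | Oc1cc(OCc2ccccc2)cc(OCc2ccccc2)c1[Si](C)(C)C | intermediate
8 | 3,5-bis(benzyloxy)-2-(trimethylsilyl)phenyl trifluoromethanesulfonate | C[Si](C)(C)c1c(OCc2ccccc2)cc(OCc2ccccc2)cc1OS(=O)(=O)C(F)(F)F | intermediate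
9 | (R)-4-benzyl-1,3-thiazolidine-2-thione | S=C1N[C@H](Cc2ccccc2)CS1 | starting material
10 | succinyl chloride | O=C(Cl)CCC(Cl)=O | starting material
11 | 1,4-bis[(4R)-4-benzyl-2-thioxo-1,3-thiazolidin-3-yl]butane-1,4-dione | O=C(CCC(=O)N1[C@H](Cc2ccccc2)CSC1=S)N1[C@H](Cc2ccccc2)CSC1=S | intermediate
12 | 4-methoxybenzaldehyde | COc1ccc(C=O)cc1 | starting material
13 | (2R)-1,4-bis[(4R)-4-benzyl-2-thioxo-1,3-thiazolidin-3-yl]-2-[(S)-(4-methoxyphenyl)(trimethylsilyloxy)methyl]butane-1,4-dione | O=C(N1[C@H](Cc2ccccc2)CSC1=S)[C@H](CC(=O)N1[C@H](Cc2ccccc2)CSC1=S)[C@H](O[Si](C)(C)C)c1ccc(OC)cc1 | intermediate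
14 | 4-(benzyloxy)benzaldehyde | O=Cc1ccc(OCc2ccccc2)cc1 | starting material
15 | (2R,3R)-1,4-bis[(4R)-4-benzyl-2-thioxo-1,3-thiazolidin-3-yl]-2-[(S)-[4-(benzyloxy)phenyl](trimethylsilyloxy)methyl]-3-[(S)-(4-methoxyphenyl)(trimethylsilyloxy)methyl]butane-1,4-dione | O=C(N1[C@H](Cc2ccccc2)CSC1=S)[C@@H]([C@H](O[Si](C)(C)C)c1ccc(OC)cc1)[C@H]([C@H](O[Si](C)(C)C)c1ccc(OCc2ccccc2)cc1)C(=O)N1[C@H](Cc2ccccc2)CSC1=S | intermediate
16 | (2R,3R)-2-[(S)-[4-(benzyloxy)phenyl](trimethylsilyloxy)methyl]-N1,N4-dimethoxy-3-[(S)-(4-methoxyphenyl)(trimethylsilyloxy)methyl]-N1,N4-dimethylbutanediamide | CON(C)C(=O)[C@@H]([C@H](O[Si](C)(C)C)c1ccc(OC)cc1)[C@H]([C@H](O[Si](C)(C)C)c1ccc(OCc2ccccc2)cc1)C(=O)N(C)OC | intermediate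
17 | 3,5-bis(benzyloxy)benzyne (1,2-didehydro-3,5-bis(benzyloxy)benzene, not isolated) | C1#CC(OCc2ccccc2)=CC(OCc2ccccc2)=C1 | intermediate
18 | dipotassium dialkoxide of the diol corresponding to 16 (not isolated) | [K+].[K+].CON(C)C(=O)[C@@H]([C@H]([O-])c1ccc(OC)cc1)[C@H]([C@H]([O-])c1ccc(OCc2ccccc2)cc1)C(=O)N(C)OC | intermediate
19 | (2S,2'S,3R,3'R)-5,5',7,7'-tetrakis(benzyloxy)-2-[4-(benzyloxy)phenyl]-2'-(4-methoxyphenyl)-[3,3'-bichromane]-4,4'-dione | COc1ccc([C@H]2Oc3cc(OCc4ccccc4)cc(OCc4ccccc4)c3C(=O)[C@@H]2[C@H]2C(=O)c3c(OCc4ccccc4)cc(OCc4ccccc4)cc3O[C@@H]2c2ccc(OCc3ccccc3)cc2)cc1 | intermediate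
20 | (2S,2'S,3R,3'R)-5,5',7,7'-tetrahydroxy-2-(4-hydroxyphenyl)-2'-(4-methoxyphenyl)-[3,3'-bichromane]-4,4'-dione | COc1ccc([C@H]2Oc3cc(O)cc(O)c3C(=O)[C@@H]2[C@H]2C(=O)c3c(O)cc(O)cc3O[C@@H]2c2ccc(O)cc2)cc1 | target

**Step count and risks**

Total step count: 9 (steps 1–3 make the aryne precursor 8; steps 4–7 make the acyclic precursor 16; steps 8 and 9 finish).
Longest linear sequence: 6 steps (steps 4 to 9, from 9 and 10 to 20).

Steps most likely to fail:

1. Step 8 (proposed new method). The unveiled alkoxide may undergo retro-aldol cleavage or lactonisation onto the γ-amide before an aryne is at hand. The aryl anion may be quenched by a proton and leave an uncyclised aryl ether. The liberated amide base may open the finished pyranone rings by retro-oxa-Michael reaction, with loss of configuration at C2 and C3. The fallback sets out from 16, rejoins at 19 and uses only known reactions in which ether formation and ring closure are separate events. 16 is desilylated (K2CO3, MeOH, 0 °C) to the diol (2R,3R)-2-[(S)-[4-(benzyloxy)phenyl](hydroxy)methyl]-3-[(S)-hydroxy(4-methoxyphenyl)methyl]-N1,N4-dimethoxy-N1,N4-dimethylbutanediamide F1. Both free hydroxyl groups are then O-arylated with retention by O–H insertion into aryne 17, generated from 8 with CsF in MeCN at rt, where the solvent supplies the proton for the aryl anion; this should give the bis(aryl ether) (2R,3R)-2-[(S)-[4-(benzyloxy)phenyl][3,5-bis(benzyloxy)phenoxy]methyl]-3-[(S)-[3,5-bis(benzyloxy)phenoxy](4-methoxyphenyl)methyl]-N1,N4-dimethoxy-N1,N4-dimethylbutanediamide F2. LiAlH4 (THF, −78 °C) reduces both Weinreb amides to the dialdehyde (2R,3R)-2-[(S)-[4-(benzyloxy)phenyl][3,5-bis(benzyloxy)phenoxy]methyl]-3-[(S)-[3,5-bis(benzyloxy)phenoxy](4-methoxyphenyl)methyl]butanedial F3, which is oxidised at once by Pinnick oxidation (NaClO2, NaH2PO4, 2-methyl-2-butene, t-BuOH/H2O) to (2R,3R)-2-[(S)-[4-(benzyloxy)phenyl][3,5-bis(benzyloxy)phenoxy]methyl]-3-[(S)-[3,5-bis(benzyloxy)phenoxy](4-methoxyphenyl)methyl]butanedioic acid F4. (COCl)2 with DMF (cat.) in CH2Cl2 gives (2R,3R)-2-[(S)-[4-(benzyloxy)phenyl][3,5-bis(benzyloxy)phenoxy]methyl]-3-[(S)-[3,5-bis(benzyloxy)phenoxy](4-methoxyphenyl)methyl]butanedioyl dichloride F5, and SnCl4 (CH2Cl2, −78 → −20 °C) closes both rings C by intramolecular Friedel–Crafts acylation ortho to the ether oxygen (again the C4–C4a bond) to give 19.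

2. Step 6. Catalytic soft enolisation may be too slow at the β-branched acyl group, the facial selectivity may erode through mismatch with the resident stereocenters, and the silyloxy group of the first half may be lost by β-elimination during long exposure to Et3N. The fallback sets out from 13 and rejoins at 19. It replaces the catalytic anti-aldol by a stoichiometric, chelation-controlled titanium syn-aldol that is asked to fix only the carbinol centre, and it leaves the neighbouring α-centre to be corrected at the end under thermodynamic control. 13 is converted at the unbranched methylene into its chlorotitanium enolate (TiCl4, i-Pr2NEt, CH2Cl2, −78 °C). This enolate should add to 14 through the chelated chair transition state (thiocarbonyl sulfur bound to titanium), in which the (R)-auxiliary directs the opposite enolate face from that of step 6. The expected product is the syn adduct with the carbinol carbon S, as required, and the α-carbon S, (2S,3R)-1,4-bis[(4R)-4-benzyl-2-thioxo-1,3-thiazolidin-3-yl]-2-[(S)-[4-(benzyloxy)phenyl](hydroxy)methyl]-3-[(S)-(4-methoxyphenyl)(trimethylsilyloxy)methyl]butane-1,4-dione F6. Silylation without delay (TMSCl, imidazole, CH2Cl2, 0 °C) gives (2S,3R)-1,4-bis[(4R)-4-benzyl-2-thioxo-1,3-thiazolidin-3-yl]-2-[(S)-[4-(benzyloxy)phenyl](trimethylsilyloxy)methyl]-3-[(S)-(4-methoxyphenyl)(trimethylsilyloxy)methyl]butane-1,4-dione F7. Aminolysis under the conditions of step 7 gives (2S,3R)-2-[(S)-[4-(benzyloxy)phenyl](trimethylsilyloxy)methyl]-N1,N4-dimethoxy-3-[(S)-(4-methoxyphenyl)(trimethylsilyloxy)methyl]-N1,N4-dimethylbutanediamide F8. Annulation with 8 under the conditions of step 8 gives the biflavanone whose benzyloxyphenyl half is 2,3-cis, (2S,2'S,3S,3'R)-5,5',7,7'-tetrakis(benzyloxy)-2-[4-(benzyloxy)phenyl]-2'-(4-methoxyphenyl)-[3,3'-bichromane]-4,4'-dione F9. The misconfigured carbon is α to a ketone, and 2,3-trans is expected to be the more stable arrangement of a 3-substituted flavanone. Brief treatment with DBU (cat., CH2Cl2, 0 °C) should therefore epimerise that carbon alone through the enol and give 19.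

3. Step 2. Lithiation may occur at a benzylic CH2 of the benzyl ethers (followed by 1,2-Wittig rearrangement) or between the two benzyloxy groups instead of next to the carbamate. The fallback sets out from 1, rejoins at 8 (bypassing steps 1–3) and places the silicon by halogen–metal exchange instead of deprotonation. Ortho-selective bromination of 1 (NBS, i-Pr2NH (cat.), CH2Cl2, 0 °C) gives 3,5-bis(benzyloxy)-2-bromophenol F10. O-Silylation (HMDS, THF, reflux) gives [3,5-bis(benzyloxy)-2-bromophenoxy]trimethylsilane F11. n-BuLi (THF, −78 °C) then effects bromine–lithium exchange and retro-Brook O→C silyl migration to the lithium salt of 7, which is triflated in the same flask (Tf2O, −78 °C → rt) to 8.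

Further compounds
F1 | step 8 | (2R,3R)-2-[(S)-[4-(benzyloxy)phenyl](hydroxy)methyl]-3-[(S)-hydroxy(4-methoxyphenyl)methyl]-N1,N4-dimethoxy-N1,N4-dimethylbutanediamide | CON(C)C(=O)[C@@H]([C@H](O)c1ccc(OC)cc1)[C@H]([C@H](O)c1ccc(OCc2ccccc2)cc1)C(=O)N(C)OC
F2 | step 8 | (2R,3R)-2-[(S)-[4-(benzyloxy)phenyl][3,5-bis(benzyloxy)phenoxy]methyl]-3-[(S)-[3,5-bis(benzyloxy)phenoxy](4-methoxyphenyl)methyl]-N1,N4-dimethoxy-N1,N4-dimethylbutanediamide | CON(C)C(=O)[C@@H]([C@H](Oc1cc(OCc2ccccc2)cc(OCc2ccccc2)c1)c1ccc(OC)cc1)[C@H]([C@H](Oc1cc(OCc2ccccc2)cc(OCc2ccccc2)c1)c1ccc(OCc2ccccc2)cc1)C(=O)N(C)OC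
F3 | step 8 | (2R,3R)-2-[(S)-[4-(benzyloxy)phenyl][3,5-bis(benzyloxy)phenoxy]methyl]-3-[(S)-[3,5-bis(benzyloxy)phenoxy](4-methoxyphenyl)methyl]butanedial | O=C[C@@H]([C@H](Oc1cc(OCc2ccccc2)cc(OCc2ccccc2)c1)c1ccc(OC)cc1)[C@H]([C@H](Oc1cc(OCc2ccccc2)cc(OCc2ccccc2)c1)c1ccc(OCc2ccccc2)cc1)C=O
F4 | step 8 | (2R,3R)-2-[(S)-[4-(benzyloxy)phenyl][3,5-bis(benzyloxy)phenoxy]methyl]-3-[(S)-[3,5-bis(benzyloxy)phenoxy](4-methoxyphenyl)methyl]butanedioic acid | OC(=O)[C@@H]([C@H](Oc1cc(OCc2ccccc2)cc(OCc2ccccc2)c1)c1ccc(OC)cc1)[C@H]([C@H](Oc1cc(OCc2ccccc2)cc(OCc2ccccc2)c1)c1ccc(OCc2ccccc2)cc1)C(=O)O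
F5 | step 8 | (2R,3R)-2-[(S)-[4-(benzyloxy)phenyl][3,5-bis(benzyloxy)phenoxy]methyl]-3-[(S)-[3,5-bis(benzyloxy)phenoxy](4-methoxyphenyl)methyl]butanedioyl dichloride | ClC(=O)[C@@H]([C@H](Oc1cc(OCc2ccccc2)cc(OCc2ccccc2)c1)c1ccc(OC)cc1)[C@H]([C@H](Oc1cc(OCc2ccccc2)cc(OCc2ccccc2)c1)c1ccc(OCc2ccccc2)cc1)C(=O)Cl
F6 | step 6 | (2S,3R)-1,4-bis[(4R)-4-benzyl-2-thioxo-1,3-thiazolidin-3-yl]-2-[(S)-[4-(benzyloxy)phenyl](hydroxy)methyl]-3-[(S)-(4-methoxyphenyl)(trimethylsilyloxy)methyl]butane-1,4-dione | O=C(N1[C@H](Cc2ccccc2)CSC1=S)[C@@H]([C@H](O[Si](C)(C)C)c1ccc(OC)cc1)[C@@H]([C@H](O)c1ccc(OCc2ccccc2)cc1)C(=O)N1[C@H](Cc2ccccc2)CSC1=S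
F7 | step 6 | (2S,3R)-1,4-bis[(4R)-4-benzyl-2-thioxo-1,3-thiazolidin-3-yl]-2-[(S)-[4-(benzyloxy)phenyl](trimethylsilyloxy)methyl]-3-[(S)-(4-methoxyphenyl)(trimethylsilyloxy)methyl]butane-1,4-dione | O=C(N1[C@H](Cc2ccccc2)CSC1=S)[C@@H]([C@H](O[Si](C)(C)C)c1ccc(OC)cc1)[C@@H]([C@H](O[Si](C)(C)C)c1ccc(OCc2ccccc2)cc1)C(=O)N1[C@H](Cc2ccccc2)CSC1=S
F8 | step 6 | (2S,3R)-2-[(S)-[4-(benzyloxy)phenyl](trimethylsilyloxy)methyl]-N1,N4-dimethoxy-3-[(S)-(4-methoxyphenyl)(trimethylsilyloxy)methyl]-N1,N4-dimethylbutanediamide | CON(C)C(=O)[C@@H]([C@H](O[Si](C)(C)C)c1ccc(OC)cc1)[C@@H]([C@H](O[Si](C)(C)C)c1ccc(OCc2ccccc2)cc1)C(=O)N(C)OC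
F9 | step 6 | (2S,2'S,3S,3'R)-5,5',7,7'-tetrakis(benzyloxy)-2-[4-(benzyloxy)phenyl]-2'-(4-methoxyphenyl)-[3,3'-bichromane]-4,4'-dione | COc1ccc([C@H]2Oc3cc(OCc4ccccc4)cc(OCc4ccccc4)c3C(=O)[C@@H]2[C@@H]2C(=O)c3c(OCc4ccccc4)cc(OCc4ccccc4)cc3O[C@@H]2c2ccc(OCc3ccccc3)cc2)cc1
F10 | step 2 | 3,5-bis(benzyloxy)-2-bromophenol | Oc1cc(OCc2ccccc2)cc(OCc2ccccc2)c1Br
F11 | step 2 | [3,5-bis(benzyloxy)-2-bromophenoxy]trimethylsilane | C[Si](C)(C)Oc1cc(OCc2ccccc2)cc(OCc2ccccc2)c1Br
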